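**Assumption:** the target SMILES has no stereodescriptor and the molecule has no stereocentre, so it is made as drawn, with the hindered C2–C1' axis left undefined; tert-butyl (2-methylbut-3-en-2-yl) carbonate is taken as a purchasable catalogue reagent.

## Retrosynthetic overview

1. The target comes from its 5,7,4'-tris-MOM ether; acetal cleavage is the only step after the last ring closure.
2. The dimethylpyran ring is closed last, by dehydrogenation of a 2'-prenyl-3'-hydroxy flavonol to an ortho-quinone methide and oxa-6π closure, as in the oxidative cyclisation of a C-prenyl phenol in nature. In the same flask, before the oxidation, the C6' 1,1-dimethylallyl group is relayed from O3' by a para-Claisen–Cope shift.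
3. Ring C comes from a 2'-hydroxychalcone by oxidative cyclisation (chalcone to flavonol); the chalcone is made in the same flask from a prenylated phloroacetophenone and a benzaldehyde.
4. The ketone comes from 2,4,6-trihydroxyacetophenone (C-prenylation, bis-MOM). The aldehyde comes from 3,4-dihydroxybenzaldehyde (MOM; O-1,1-dimethylallylation and ortho-Claisen; second O-1,1-dimethylallylation).
5. Ring order: rings A and B are bought, ring C is formed in step 7, the dimethylpyran ring in step 8.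

## Route

**Step 1**
Reactants: 1 2,4,6-trihydroxyacetophenone; 2 prenyl bromide
Product: 3 1-[2,4,6-trihydroxy-3-(3-methylbut-2-en-1-yl)phenyl]ethan-1-one
Conditions: prenyl bromide (1.0 equiv), 10% aq KOH, 0 °C → rt
Reagents that add atoms: 2 prenyl bromide (1-bromo-3-methylbut-2-ene), CC(C)=CCBr
Why: Friedel–Crafts-type C-alkylation of the ambident phloroacetophenone anion, which in water reacts at ring carbon; C3 and C5 are equivalent, so only one mono-C-prenyl product can form (moderate yield, the di-C-prenyl by-product is separated).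

**Step 2**
Reactants: 3 1-[2,4,6-trihydroxy-3-(3-methylbut-2-en-1-yl)phenyl]ethan-1-one; 4 chloromethyl methyl ether
Product: 5 1-[2-hydroxy-4,6-bis(methoxymethoxy)-3-(3-methylbut-2-en-1-yl)phenyl]ethan-1-one
Conditions: MOMCl (2.3 equiv), K2CO3 (3 equiv), acetone, 0 °C → rt
Reagents that add atoms: 4 chloromethyl methyl ether (MOMCl), COCCl
Why: Williamson-type MOM protection goes to the 4-OH and the less hindered 6-OH, while the 2-OH flanked by prenyl and acetyl stays chelated to the carbonyl; this free OH later becomes O1, which fixes the prenyl group at C8.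

**Step 3**
Reactants: 6 3,4-dihydroxybenzaldehyde; 4 chloromethyl methyl ether
Product: 7 3-hydroxy-4-(methoxymethoxy)benzaldehyde
Conditions: MOMCl (1.05 equiv), K2CO3 (1.1 equiv), acetone, 0 °C → rt
Reagents that add atoms: 4 chloromethyl methyl ether (MOMCl), COCCl
Why: chemoselective O-alkylation, because the 4-OH para to the formyl group is the more acidic phenol and is the one ionised by one equivalent of weak base.

**Step 4**
Reactants: 7 3-hydroxy-4-(methoxymethoxy)benzaldehyde; 8 tert-butyl (2-methylbut-3-en-2-yl) carbonate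
Product: 9 4-(methoxymethoxy)-3-[(2-methylbut-3-en-2-yl)oxy]benzaldehyde
Conditions: 8 (1.5 equiv), Pd(PPh3)4 (3 mol %), THF, 0 °C → rt
Reagents that add atoms: 8 tert-butyl (2-methylbut-3-en-2-yl) carbonate, C=CC(C)(C)OC(=O)OC(C)(C)C
Why: Tsuji–Trost O-allylation, in which zerovalent palladium ionises the tertiary allyl carbonate with loss of CO2, the tert-butoxide formed deprotonates the phenol, and the phenoxide attacks the more substituted allyl terminus under kinetic control to give the tertiary aryl ether.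

**Step 5**
Reactants: 9 4-(methoxymethoxy)-3-[(2-methylbut-3-en-2-yl)oxy]benzaldehyde
Product: 10 3-hydroxy-4-(methoxymethoxy)-2-(3-methylbut-2-en-1-yl)benzaldehyde
Conditions: degassed PhMe, 110 °C (sealed tube), 3 h
Reagents that add atoms: none
Why: aromatic ortho-Claisen rearrangement ([3,3]) to C2, the only unsubstituted ortho carbon; allylic inversion turns the 1,1-dimethylallyl ether into a normal prenyl C-substituent and enolisation restores the phenol.

**Step 6**
Reactants: 10 3-hydroxy-4-(methoxymethoxy)-2-(3-methylbut-2-en-1-yl)benzaldehyde; 8 tert-butyl (2-methylbut-3-en-2-yl) carbonate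
Product: 11 4-(methoxymethoxy)-3-[(2-methylbut-3-en-2-yl)oxy]-2-(3-methylbut-2-en-1-yl)benzaldehyde
Conditions: 8 (2 equiv), Pd(PPh3)4 (5 mol %), THF, 0 °C; product stored cold
Reagents that add atoms: 8 tert-butyl (2-methylbut-3-en-2-yl) carbonate, C=CC(C)(C)OC(=O)OC(C)(C)C
Why: the same Tsuji–Trost O-allylation, now on a phenol flanked on both sides; kept at 0 °C so that the kinetic tertiary ether does not isomerise to the linear prenyl ether.

**Step 7**
Reactants: 5 1-[2-hydroxy-4,6-bis(methoxymethoxy)-3-(3-methylbut-2-en-1-yl)phenyl]ethan-1-one; 11 4-(methoxymethoxy)-3-[(2-methylbut-3-en-2-yl)oxy]-2-(3-methylbut-2-en-1-yl)benzaldehyde; 12 hydrogen peroxide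
Product: 14 3-hydroxy-5,7-bis(methoxymethoxy)-2-[4-(methoxymethoxy)-3-[(2-methylbut-3-en-2-yl)oxy]-2-(3-methylbut-2-en-1-yl)phenyl]-8-(3-methylbut-2-en-1-yl)-4H-chromen-4-one, via chalcone 13 (not isolated)
Conditions: KOH (10 equiv), EtOH, rt, 36 h; then 30% aq H2O2 (5 equiv), 0 °C → rt; work-up at pH 5–6 (aq NaH2PO4)
Reagents that add atoms: 12 hydrogen peroxide, OO
Why: Claisen–Schmidt condensation gives the (E)-chalcone, and Algar–Flynn–Oyamada oxidative cyclisation then closes ring C through the only free phenol with oxygenation at C3 and dehydrogenation, the laboratory counterpart of the chalcone to flavonol line; the electron-rich prenyl and allyl alkenes are inert to nucleophilic alkaline peroxide, and the B ring carries no free phenol at this stage.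

**Step 8**
Reactants: 14 3-hydroxy-5,7-bis(methoxymethoxy)-2-[4-(methoxymethoxy)-3-[(2-methylbut-3-en-2-yl)oxy]-2-(3-methylbut-2-en-1-yl)phenyl]-8-(3-methylbut-2-en-1-yl)-4H-chromen-4-one
Product: 17 3-hydroxy-5,7-bis(methoxymethoxy)-2-[8-(methoxymethoxy)-2,2-dimethyl-6-(2-methylbut-3-en-2-yl)-2H-chromen-5-yl]-8-(3-methylbut-2-en-1-yl)-4H-chromen-4-one, via rearranged phenol 15 (not isolated), via ortho-quinone methide 16 (not isolated)
Conditions: degassed PhCl, 135 °C (sealed tube), 4 h; cool to 20 °C; DDQ (1.15 equiv), 20 → 60 °C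
Reagents that add atoms: none
Why: Proposed new method: the 1,1-dimethylallyl ether at O3' has both ortho carbons blocked (C2' prenyl, C4' OMOM), so it can only pass the allyl unit on by two successive [3,3] shifts (ortho-Claisen, then Cope) to the para carbon C6', and the double inversion delivers it there as the 1,1-dimethylallyl group and frees the 3'-OH; DDQ then removes hydride from the benzylic and allylic CH2 of the neighbouring prenyl group to give the ortho-quinone methide, which closes by oxa-6π electrocyclisation to the 2,2-dimethyl-2H-chromene, as a C-prenyl phenol is thought to close in nature; the closest known reaction types are the para-Claisen (Claisen–Cope) rearrangement of 2,6-disubstituted aryl allyl ethers and the DDQ cyclodehydrogenation of ortho-prenylphenols, here run in one flask on a flavonol; the 7-OMOM group keeps the C8 prenyl group out of the cyclisation and no stereocentre is formed.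

**Step 9**
Reactants: 17 3-hydroxy-5,7-bis(methoxymethoxy)-2-[8-(methoxymethoxy)-2,2-dimethyl-6-(2-methylbut-3-en-2-yl)-2H-chromen-5-yl]-8-(3-methylbut-2-en-1-yl)-4H-chromen-4-one
Product: 18 3,5,7-trihydroxy-2-[8-hydroxy-2,2-dimethyl-6-(2-methylbut-3-en-2-yl)-2H-chromen-5-yl]-8-(3-methylbut-2-en-1-yl)-4H-chromen-4-one
Conditions: 3 M aq HCl/MeOH (1:10), 40 °C, monitored and stopped at full conversion
Reagents that add atoms: none
Why: acid-catalysed acetal exchange with methanol cleaves the three MOM ethers; the acid is kept dilute and the temperature low so that the chromene, the 1,1-dimethylallyl group and the C8 prenyl group (next to the new 7-OH) are not hydroalkoxylated.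

## Compound list

1 | 1-(2,4,6-trihydroxyphenyl)ethan-1-one (2,4,6-trihydroxyacetophenone) | CC(=O)c1c(O)cc(O)cc1O | starting material
2 | 1-bromo-3-methylbut-2-ene (prenyl bromide) | CC(C)=CCBr | starting material
3 | 1-[2,4,6-trihydroxy-3-(3-methylbut-2-en-1-yl)phenyl]ethan-1-one | CC(=O)c1c(O)c(CC=C(C)C)c(O)cc1O | intermediate
4 | chloromethyl methyl ether (MOMCl) | COCCl | starting material
5 | 1-[2-hydroxy-4,6-bis(methoxymethoxy)-3-(3-methylbut-2-en-1-yl)phenyl]ethan-1-one | CC(=O)c1c(O)c(CC=C(C)C)c(OCOC)cc1OCOC | intermediate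
6 | 3,4-dihydroxybenzaldehyde | O=Cc1ccc(O)c(O)c1 | starting material
7 | 3-hydroxy-4-(methoxymethoxy)benzaldehyde | O=Cc1ccc(OCOC)c(O)c1 | intermediate
8 | tert-butyl (2-methylbut-3-en-2-yl) carbonate | C=CC(C)(C)OC(=O)OC(C)(C)C | starting material
9 | 4-(methoxymethoxy)-3-[(2-methylbut-3-en-2-yl)oxy]benzaldehyde | O=Cc1ccc(OCOC)c(OC(C)(C)C=C)c1 | intermediate
10 | 3-hydroxy-4-(methoxymethoxy)-2-(3-methylbut-2-en-1-yl)benzaldehyde | O=Cc1ccc(OCOC)c(O)c1CC=C(C)C | intermediate
11 | 4-(methoxymethoxy)-3-[(2-methylbut-3-en-2-yl)oxy]-2-(3-methylbut-2-en-1-yl)benzaldehyde | O=Cc1ccc(OCOC)c(OC(C)(C)C=C)c1CC=C(C)C | intermediate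
12 | hydrogen peroxide | OO | starting material
13 | (E)-1-[2-hydroxy-4,6-bis(methoxymethoxy)-3-(3-methylbut-2-en-1-yl)phenyl]-3-[4-(methoxymethoxy)-3-[(2-methylbut-3-en-2-yl)oxy]-2-(3-methylbut-2-en-1-yl)phenyl]prop-2-en-1-one (chalcone) | O=C(/C=C/c1ccc(OCOC)c(OC(C)(C)C=C)c1CC=C(C)C)c1c(O)c(CC=C(C)C)c(OCOC)cc1OCOC | intermediate (not isolated)
14 | 3-hydroxy-5,7-bis(methoxymethoxy)-2-[4-(methoxymethoxy)-3-[(2-methylbut-3-en-2-yl)oxy]-2-(3-methylbut-2-en-1-yl)phenyl]-8-(3-methylbut-2-en-1-yl)-4H-chromen-4-one | O=c1c(O)c(-c2ccc(OCOC)c(OC(C)(C)C=C)c2CC=C(C)C)oc2c(CC=C(C)C)c(OCOC)cc(OCOC)c12 | intermediate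
15 | 3-hydroxy-2-[3-hydroxy-4-(methoxymethoxy)-6-(2-methylbut-3-en-2-yl)-2-(3-methylbut-2-en-1-yl)phenyl]-5,7-bis(methoxymethoxy)-8-(3-methylbut-2-en-1-yl)-4H-chromen-4-one (rearranged phenol) | O=c1c(O)c(-c2c(C(C)(C)C=C)cc(OCOC)c(O)c2CC=C(C)C)oc2c(CC=C(C)C)c(OCOC)cc(OCOC)c12 | intermediate (not isolated)
16 | 3-hydroxy-5,7-bis(methoxymethoxy)-2-[(6Z)-4-(methoxymethoxy)-2-(2-methylbut-3-en-2-yl)-6-(3-methylbut-2-en-1-ylidene)-5-oxocyclohexa-1,3-dien-1-yl]-8-(3-methylbut-2-en-1-yl)-4H-chromen-4-one (ortho-quinone methide) | CC(C)=C/C=C1\C(=O)C(OCOC)=CC(C(C)(C)C=C)=C1c1oc2c(CC=C(C)C)c(OCOC)cc(OCOC)c2c(=O)c1O | intermediate (not isolated)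
17 | 3-hydroxy-5,7-bis(methoxymethoxy)-2-[8-(methoxymethoxy)-2,2-dimethyl-6-(2-methylbut-3-en-2-yl)-2H-chromen-5-yl]-8-(3-methylbut-2-en-1-yl)-4H-chromen-4-one | C=CC(C)(C)c1cc(OCOC)c2c(c1-c1oc3c(CC=C(C)C)c(OCOC)cc(OCOC)c3c(=O)c1O)C=CC(C)(C)O2 | intermediate
18 | 3,5,7-trihydroxy-2-[8-hydroxy-2,2-dimethyl-6-(2-methylbut-3-en-2-yl)-2H-chromen-5-yl]-8-(3-methylbut-2-en-1-yl)-4H-chromen-4-one (CNP0241222.0) | C=CC(C)(C)c1cc(O)c2c(c1-c1oc3c(CC=C(C)C)c(O)cc(O)c3c(=O)c1O)C=CC(C)(C)O2 | target

## Step count and risk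

Total step count: 9 (steps 1–2 make ketone 5, steps 3–6 make aldehyde 11, steps 7–9 join and finish).
Longest linear sequence: 7 steps (6 → 7 → 9 → 10 → 11 → 14 → 17 → 18).

**Most likely to fail, 1: step 8.** The tertiary ether of 14 may lose isoprene instead of rearranging, since C6' lies next to the bulky chromonyl group, and DDQ may attack the flavonol enol. The fallback moves the sigmatropic transfer to the aldehyde stage, where the para carbon is flanked only by a formyl group. It sets out from 11: heating 11 alone (degassed PhCl, 130 °C) gives 3-hydroxy-4-(methoxymethoxy)-6-(2-methylbut-3-en-2-yl)-2-(3-methylbut-2-en-1-yl)benzaldehyde F1. Condensation of F1 with 5 under the step 7 conditions (extra KOH for the free phenol) passes through (E)-1-[2-hydroxy-4,6-bis(methoxymethoxy)-3-(3-methylbut-2-en-1-yl)phenyl]-3-[3-hydroxy-4-(methoxymethoxy)-6-(2-methylbut-3-en-2-yl)-2-(3-methylbut-2-en-1-yl)phenyl]prop-2-en-1-one F2 and, after alkaline H2O2, comes back to the route at 15. Phenol 15 is then isolated and treated with DDQ alone (PhCl, 60 °C) to give 17.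

**Most likely to fail, 2: step 7.** A chalcone with an alkoxy group ortho to the ketone can give the aurone instead of the flavonol under alkaline H2O2. The fallback builds ring C without a chalcone and adds the C3 oxygen afterwards. It sets out from 11 and 5:
- Pinnick oxidation of 11 (NaClO2, NaH2PO4, 2-methylbut-2-ene, t-BuOH/H2O) gives 4-(methoxymethoxy)-3-[(2-methylbut-3-en-2-yl)oxy]-2-(3-methylbut-2-en-1-yl)benzoic acid F3.
- Esterification with the phenol of 5 (EDC·HCl, DMAP, CH2Cl2) gives 2-acetyl-3,5-bis(methoxymethoxy)-6-(3-methylbut-2-en-1-yl)phenyl 4-(methoxymethoxy)-3-[(2-methylbut-3-en-2-yl)oxy]-2-(3-methylbut-2-en-1-yl)benzoate F4.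
- Baker–Venkataraman acyl shift (KOH, pyridine, 50 °C) gives 1-[2-hydroxy-4,6-bis(methoxymethoxy)-3-(3-methylbut-2-en-1-yl)phenyl]-3-[4-(methoxymethoxy)-3-[(2-methylbut-3-en-2-yl)oxy]-2-(3-methylbut-2-en-1-yl)phenyl]propane-1,3-dione F5.
- Buffered cyclodehydration (NaOAc, AcOH, 50 °C) gives 5,7-bis(methoxymethoxy)-2-[4-(methoxymethoxy)-3-[(2-methylbut-3-en-2-yl)oxy]-2-(3-methylbut-2-en-1-yl)phenyl]-8-(3-methylbut-2-en-1-yl)-4H-chromen-4-one F6.
- C3 lithiation (LiN(iPr)2, THF, −78 °C) and trapping with B(OMe)3 gives dimethyl [5,7-bis(methoxymethoxy)-2-[4-(methoxymethoxy)-3-[(2-methylbut-3-en-2-yl)oxy]-2-(3-methylbut-2-en-1-yl)phenyl]-8-(3-methylbut-2-en-1-yl)-4-oxo-4H-chromen-3-yl]boronate F7 in the flask.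
- Oxidation of F7 with NaBO3 (THF/H2O, 0 °C) comes back to the route at 14.

**Most likely to fail, 3: step 6.** The phenol of 10 is flanked on both sides, so the palladium allylation may be slow or may give the linear prenyl ether, which would later deliver the wrong C5 isomer. The fallback makes the tertiary C–O bond by propargylation and then reduces. It sets out from 10: 3-chloro-3-methylbut-1-yne, DBU and CuCl2 (cat.) in MeCN at 0 °C give 4-(methoxymethoxy)-3-[(2-methylbut-3-yn-2-yl)oxy]-2-(3-methylbut-2-en-1-yl)benzaldehyde F8. Semi-hydrogenation of F8 (H2, 1 atm, Pd on CaCO3 poisoned with Pb(OAc)2, quinoline, EtOAc, rt) comes back to the route at 11.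

## Further compounds

F1 | step 8 | 3-hydroxy-4-(methoxymethoxy)-6-(2-methylbut-3-en-2-yl)-2-(3-methylbut-2-en-1-yl)benzaldehyde | O=Cc1c(C(C)(C)C=C)cc(OCOC)c(O)c1CC=C(C)C
F2 | step 8 | (E)-1-[2-hydroxy-4,6-bis(methoxymethoxy)-3-(3-methylbut-2-en-1-yl)phenyl]-3-[3-hydroxy-4-(methoxymethoxy)-6-(2-methylbut-3-en-2-yl)-2-(3-methylbut-2-en-1-yl)phenyl]prop-2-en-1-one | O=C(/C=C/c1c(C(C)(C)C=C)cc(OCOC)c(O)c1CC=C(C)C)c1c(O)c(CC=C(C)C)c(OCOC)cc1OCOC
F3 | step 7 | 4-(methoxymethoxy)-3-[(2-methylbut-3-en-2-yl)oxy]-2-(3-methylbut-2-en-1-yl)benzoic acid | OC(=O)c1ccc(OCOC)c(OC(C)(C)C=C)c1CC=C(C)C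
F4 | step 7 | 2-acetyl-3,5-bis(methoxymethoxy)-6-(3-methylbut-2-en-1-yl)phenyl 4-(methoxymethoxy)-3-[(2-methylbut-3-en-2-yl)oxy]-2-(3-methylbut-2-en-1-yl)benzoate | CC(=O)c1c(OC(=O)c2ccc(OCOC)c(OC(C)(C)C=C)c2CC=C(C)C)c(CC=C(C)C)c(OCOC)cc1OCOC
F5 | step 7 | 1-[2-hydroxy-4,6-bis(methoxymethoxy)-3-(3-methylbut-2-en-1-yl)phenyl]-3-[4-(methoxymethoxy)-3-[(2-methylbut-3-en-2-yl)oxy]-2-(3-methylbut-2-en-1-yl)phenyl]propane-1,3-dione | O=C(CC(=O)c1ccc(OCOC)c(OC(C)(C)C=C)c1CC=C(C)C)c1c(O)c(CC=C(C)C)c(OCOC)cc1OCOC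
F6 | step 7 | 5,7-bis(methoxymethoxy)-2-[4-(methoxymethoxy)-3-[(2-methylbut-3-en-2-yl)oxy]-2-(3-methylbut-2-en-1-yl)phenyl]-8-(3-methylbut-2-en-1-yl)-4H-chromen-4-one | O=c1cc(-c2ccc(OCOC)c(OC(C)(C)C=C)c2CC=C(C)C)oc2c(CC=C(C)C)c(OCOC)cc(OCOC)c12
F7 | step 7 | dimethyl [5,7-bis(methoxymethoxy)-2-[4-(methoxymethoxy)-3-[(2-methylbut-3-en-2-yl)oxy]-2-(3-methylbut-2-en-1-yl)phenyl]-8-(3-methylbut-2-en-1-yl)-4-oxo-4H-chromen-3-yl]boronate | O=c1c(B(OC)OC)c(-c2ccc(OCOC)c(OC(C)(C)C=C)c2CC=C(C)C)oc2c(CC=C(C)C)c(OCOC)cc(OCOC)c12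
F8 | step 6 | 4-(methoxymethoxy)-3-[(2-methylbut-3-yn-2-yl)oxy]-2-(3-methylbut-2-en-1-yl)benzaldehyde | O=Cc1ccc(OCOC)c(OC(C)(C)C#C)c1CC=C(C)C
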